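**Plan**

Ring A: a1 (OMe), a2 (H), a3 (CH3), a4 (lactone C=O), a5 (ether O), a6 (CH2OH). Ring B: b1 (ether O), b2 (ester O), b3 (CH3), b4 (OH), b5 (phthalide C=O), b6 (lactol carbon, R).
Cuts: first the lactol C–O bond to the b5 carboxyl (back to a b6 formyl / b5 methyl ester pair); then, together, the a5 O–b1 ether bond and the b6–CHO bond (back to a ring B b1–b6 aryne, i.e. b1 iodide / b6 triflate); last the a4 CO–O b2 ester (back to a ring A salicylic acid and a ring B phenol).
Enabling feature: the vicinal pair b1/b6 on ring B must receive an oxygen and a carbon, the signature of an aryne, and the a4 carbonyl–O–b2 ester places the a5 phenol so that it can close a seven-membered ring on b1 but cannot span to b6.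
Forward: the ring B phenol (from 2-methylphloroglucinol) and the ring A acid (from methyl orsellinate) are esterified; the central dioxepinone ring closes in the aryne step with capture of the formyl carbon; the lactol ring closes last under aqueous acid.
Stereochemistry: the only stereocentre is the lactol carbon; it is set at the end by lipase-mediated dynamic kinetic acetylation of the equilibrating racemic lactol and uncovered by neutral enzymatic deacetylation with retention.

Key step: step 13

Assumption: the lactol carbon is taken to hold its configuration in neutral, base-free media (ring–chain tautomerism through the b6 aldehyde / b5 acid needs acid or base), so it is set and released in the last two steps and the target is isolated without contact with base.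

**Route**

Step 1
Reactants: 1 2-methylphloroglucinol (2,4,6-trihydroxytoluene)
Product: 2 2,4,6-trihydroxy-3-methylbenzoic acid
Conditions: KHCO3, H2O, CO2 (1 atm), 50 °C; then cold 1 M HCl
Reagents that add atoms: carbon dioxide, O=C=O (supplied as KHCO3 under CO2)
Why: Kolbe–Schmitt carboxylation of the phloroglucinol nucleus runs under mild aqueous bicarbonate conditions at the two equivalent free ring positions, so one acid should result; it is precipitated cold because such acids lose CO2 on heating.

Step 2
Reactants: 2 2,4,6-trihydroxy-3-methylbenzoic acid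
Product: 3 methyl 2,4,6-trihydroxy-3-methylbenzoate
Conditions: MeI (1.05 equiv), KHCO3, DMF, rt
Reagents that add atoms: iodomethane, CI
Why: SN2 alkylation of the potassium carboxylate esterifies the acid, while the phenols, which KHCO3 does not deprotonate appreciably, should stay free.

Step 3
Reactants: 3 methyl 2,4,6-trihydroxy-3-methylbenzoate
Product: 4 methyl 4-{[tert-butyl(dimethyl)silyl]oxy}-2,6-dihydroxy-3-methylbenzoate
Conditions: TBSCl (1.05 equiv), imidazole, CH2Cl2, 0 °C
Reagents that add atoms: tert-butyldimethylsilyl chloride, CC(C)(C)[Si](C)(C)Cl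
Why: chemoselective silylation takes the 4-OH, the only phenol not hydrogen-bonded to the ester, and this temporary block leaves the two chelated phenols to be told apart in the next step.

Step 4
Reactants: 4 methyl 4-{[tert-butyl(dimethyl)silyl]oxy}-2,6-dihydroxy-3-methylbenzoate
Product: 5 methyl 4-{[tert-butyl(dimethyl)silyl]oxy}-2-hydroxy-3-methyl-6-{[(trifluoromethyl)sulfonyl]oxy}benzoate
Conditions: Tf2O (1.0 equiv), pyridine, CH2Cl2, −78 → −20 °C
Reagents that add atoms: trifluoromethanesulfonic anhydride, O=S(=O)(OS(=O)(=O)C(F)(F)F)C(F)(F)F
Why: O-sulfonylation with one equivalent of Tf2O should take the 6-OH, whose neighbour is a ring hydrogen, in preference to the 2-OH wedged between ester and methyl group (and buttressed by the silyl ether); the remaining phenol, then the sole hydrogen-bond partner of the ester carbonyl, should resist a second triflation.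

Step 5
Reactants: 5 methyl 4-{[tert-butyl(dimethyl)silyl]oxy}-2-hydroxy-3-methyl-6-{[(trifluoromethyl)sulfonyl]oxy}benzoate
Product: 6 methyl 2,4-dihydroxy-3-methyl-6-{[(trifluoromethyl)sulfonyl]oxy}benzoate
Conditions: KHF2, MeOH, rt
Reagents that add atoms: none
Why: fluoride-mediated desilylation with KHF2 is selective for aryl silyl ethers and, being weakly acidic, should leave the aryl triflate and the methyl ester untouched.

Step 6
Reactants: 6 methyl 2,4-dihydroxy-3-methyl-6-{[(trifluoromethyl)sulfonyl]oxy}benzoate
Product: 7 methyl 2,4-dihydroxy-5-iodo-3-methyl-6-{[(trifluoromethyl)sulfonyl]oxy}benzoate (ring B phenol; C5 = b1, C6 = b6, C4 = b2)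
Conditions: N-iodosuccinimide, MeCN, 0 °C
Reagents that add atoms: N-iodosuccinimide, O=C1CCC(=O)N1I
Why: electrophilic aromatic iodination can only occur at C5, the single unsubstituted position, which is ortho to the 4-OH and para to the 2-OH; it is done before ring A is attached so that the electron-rich a2 position cannot compete.

Step 7
Reactants: 8 methyl orsellinate (methyl 2,4-dihydroxy-6-methylbenzoate)
Product: 9 methyl 2-hydroxy-4-methoxy-6-methylbenzoate
Conditions: MeI (1.05 equiv), K2CO3, acetone, reflux
Reagents that add atoms: iodomethane, CI
Why: Williamson O-methylation is selective for the 4-OH because the 2-OH is tied up in a hydrogen bond to the ester carbonyl.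

Step 8
Reactants: 9 methyl 2-hydroxy-4-methoxy-6-methylbenzoate
Product: 10 methyl 3-formyl-2-hydroxy-4-methoxy-6-methylbenzoate
Conditions: MgCl2, Et3N, (CH2O)n, MeCN, reflux
Reagents that add atoms: paraformaldehyde (formaldehyde), C=O
Why: magnesium-mediated ortho-formylation of phenols (Casnati–Skattebøl) delivers formaldehyde within the magnesium phenoxide to the only free ortho position, C3, and a second formaldehyde oxidises the benzylic alkoxide to the aldehyde by hydride transfer.

Step 9
Reactants: 10 methyl 3-formyl-2-hydroxy-4-methoxy-6-methylbenzoate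
Product: 11 3-formyl-2-hydroxy-4-methoxy-6-methylbenzoic acid (ring A acid)
Conditions: conc. H2SO4, 0 °C → rt; then ice–water
Reagents that add atoms: water, O
Why: doubly ortho-substituted, para-methoxy benzoates ionise in cold concentrated H2SO4 to the acylium ion (A_AC1 ester hydrolysis), which water converts into the acid on quenching, whereas base hydrolysis of this hindered salicylate would be slow; the protonated carbonyl groups protect the ring from sulfonation.

Step 10
Reactants: 7 methyl 2,4-dihydroxy-5-iodo-3-methyl-6-{[(trifluoromethyl)sulfonyl]oxy}benzoate; 11 3-formyl-2-hydroxy-4-methoxy-6-methylbenzoic acid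
Product: 12 depside aldehyde, methyl 4-[(3-formyl-2-hydroxy-4-methoxy-6-methylbenzoyl)oxy]-2-hydroxy-5-iodo-3-methyl-6-{[(trifluoromethyl)sulfonyl]oxy}benzoate
Conditions: N,N'-dicyclohexylcarbodiimide, 4-(dimethylamino)pyridine (cat.), CH2Cl2, 0 °C → rt
Reagents that add atoms: none
Why: carbodiimide esterification (Steglich conditions) should join the acid to the only phenol that is not chelated, the 4-OH of 7, as in the assembly of related depsides from unprotected 3-formylsalicylic acids, and so creates the a4–CO–O–b2 tether.

Step 11
Reactants: 12 depside aldehyde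
Product: 13 depside alcohol, methyl 2-hydroxy-4-{[2-hydroxy-3-(hydroxymethyl)-4-methoxy-6-methylbenzoyl]oxy}-5-iodo-3-methyl-6-{[(trifluoromethyl)sulfonyl]oxy}benzoate
Conditions: NaBH4, THF/MeOH, −20 °C; aq. NH4Cl
Reagents that add atoms: none
Why: NaBH4 reduces the aldehyde chemoselectively at low temperature; the hindered aryl ester, the chelated methyl ester, the triflate and the iodide are inert, and the short cold reaction avoids over-reduction through an ortho-quinone methide.

Step 12
Reactants: 13 depside alcohol
Product: 14 aryne precursor, methyl 4-{[3-({[tert-butyl(dimethyl)silyl]oxy}methyl)-2-hydroxy-4-methoxy-6-methylbenzoyl]oxy}-2-hydroxy-5-iodo-3-methyl-6-{[(trifluoromethyl)sulfonyl]oxy}benzoate (b1 iodide, b6 triflate, free a5 and b4 phenols)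
Conditions: TBSCl (1.1 equiv), imidazole, DMF, 0 °C
Reagents that add atoms: tert-butyldimethylsilyl chloride, CC(C)(C)[Si](C)(C)Cl
Why: silylation of the primary benzylic alcohol is much faster than that of the two hindered, chelated phenols, so only the a6 oxygen is protected and the a5 phenol stays free for the key step.

Step 13
Reactants: 14 aryne precursor
Product: 18 depsidone aldehyde (methyl 4-({[tert-butyl(dimethyl)silyl]oxy}methyl)-6-formyl-8-hydroxy-3-methoxy-1,9-dimethyl-11-oxo-11H-dibenzo[b,e][1,4]dioxepine-7-carboxylate), via b1–b6 aryne 15 (not isolated), via b6 arylmagnesium chloride 16 (not isolated), via magnesium hemiaminal alkoxide 17 (not isolated)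
Conditions: Me3SiCH2MgCl (3.3 equiv, slow addition), THF (0.02 M), −78 → −20 °C; DMF, −20 → 0 °C; 1 M HCl
Reagents that add atoms: N,N-dimethylformamide, CN(C)C=O
Why: Proposed new method: two equivalents of Me3SiCH2MgCl turn the a5 and b4 phenols into chloromagnesium phenoxides, a third undergoes iodine–magnesium exchange at b1, and loss of the b6 triflate gives the aryne 15; the a5 phenoxide then adds in the ring B plane to b1, and the b6 arylmagnesium 16 so formed, stabilised by chelation to the b5 ester, is formylated by DMF through 17. The closest known reactions are aryne generation from 2-iodoaryl triflates with Me3SiCH2MgCl, addition of phenoxides to arynes, Bouveault formylation of arylmagnesium halides and, for the ring itself, copper-mediated intramolecular O-arylation of 2-halophenyl salicylates; new is the tethered phenoxide addition with capture of the aryl anion in one flask. The seven-membered dioxepinone ring closes by a 7-exo-dig-type attack of oxygen on the aryne carbon b1 (the partner carbon b6 stays outside the new ring), for which the depside ester must rotate into its s-trans, lactone-like conformer. No stereocentre is formed. The step needs regioselectivity for b1, which the tether secures because a ring closed on b6 would have to bridge the meta positions b2 and b6, and chemoselectivity over three esters and the silyl ether, which rests on the low nucleophilicity of Me3SiCH2MgCl at −78 °C, on the chelated b4 phenoxide shielding the b5 ester and on the two ortho substituents shielding the depside carbonyl. A formamide is used as the electrophile, not CO2, so that the new carbon arrives at the aldehyde level next to the b5 ester, which fixes b6 as the future lactol carbon and avoids a later selective reduction of a phthalic half ester.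

Step 14
Reactants: 18 depsidone aldehyde
Product: 19 racemic lactol (depsidone with a1 OMe, a3 CH3, a6 CH2OH, b3 CH3, b4 OH and a 3-hydroxyphthalide fused at b5/b6, lactol carbon on b6)
Conditions: 1 M H2SO4 (aq.)/THF 1:3, 45 °C
Reagents that add atoms: water, O
Why: dilute aqueous acid hydrolyses the primary silyl ether and lets the hydrate of the b6 aldehyde attack the neighbouring b5 ester (acid-catalysed lactonisation with neighbouring-group participation, loss of MeOH), which should give the ring tautomer of the 2-formylbenzoic acid as the racemic lactol while the hindered depsidone lactone survives.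

Step 15
Reactants: 19 racemic lactol
Product: 20 (R)-lactol acetate with a6 CH2OAc (diacetate of the target, b4 OH free)
Conditions: immobilised lipase from Burkholderia cepacia (Amano PS), vinyl acetate (excess), Et3N (cat.), THF, 35 °C
Reagents that add atoms: vinyl acetate, C=COC(C)=O
Why: lipase-catalysed irreversible transacetylation under dynamic kinetic resolution: the lactol enantiomers interconvert through the ring-opened aldehyde–carboxylate (accelerated by Et3N) while the enzyme acetylates one of them, expected from the empirical size rule for lipases (aryl carbon large, ring oxygen medium) to be the R lactol, so the R acetate should accumulate; the primary a6 alcohol is acetylated as well and the chelated b4 phenol is not.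

Step 16
Reactants: 20 (R)-lactol acetate with a6 CH2OAc
Product: 21 target, (R)-lactol (cryptostictic acid constitution; (1R)-1,4-dihydroxy-11-(hydroxymethyl)-10-methoxy-5,8-dimethyl depsidone phthalide)
Conditions: immobilised lipase from Burkholderia cepacia (Amano PS), n-BuOH, tert-butyl methyl ether/THF, 25 °C; filtration, crystallisation
Reagents that add atoms: none
Why: lipase-catalysed alcoholysis with n-butanol removes both acetyl groups under neutral, water-free conditions by acyl–oxygen cleavage, so the C–O bond at the lactol carbon is untouched and the R configuration is retained; the enzyme's preference for the R acetate should further enrich the product.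

**Compound list**

1 | 2-methylphloroglucinol (2,4,6-trihydroxytoluene) | Cc1c(O)cc(O)cc1O | starting material
2 | 2,4,6-trihydroxy-3-methylbenzoic acid | OC(=O)c1c(O)c(C)c(O)cc1O | intermediate
3 | methyl 2,4,6-trihydroxy-3-methylbenzoate | COC(=O)c1c(O)c(C)c(O)cc1O | intermediate
4 | methyl 4-{[tert-butyl(dimethyl)silyl]oxy}-2,6-dihydroxy-3-methylbenzoate | COC(=O)c1c(O)c(C)c(O[Si](C)(C)C(C)(C)C)cc1O | intermediate
5 | methyl 4-{[tert-butyl(dimethyl)silyl]oxy}-2-hydroxy-3-methyl-6-{[(trifluoromethyl)sulfonyl]oxy}benzoate | COC(=O)c1c(O)c(C)c(O[Si](C)(C)C(C)(C)C)cc1OS(=O)(=O)C(F)(F)F | intermediate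
6 | methyl 2,4-dihydroxy-3-methyl-6-{[(trifluoromethyl)sulfonyl]oxy}benzoate | COC(=O)c1c(O)c(C)c(O)cc1OS(=O)(=O)C(F)(F)F | intermediate
7 | methyl 2,4-dihydroxy-5-iodo-3-methyl-6-{[(trifluoromethyl)sulfonyl]oxy}benzoate | COC(=O)c1c(O)c(C)c(O)c(I)c1OS(=O)(=O)C(F)(F)F | intermediate
8 | methyl orsellinate (methyl 2,4-dihydroxy-6-methylbenzoate) | COC(=O)c1c(C)cc(O)cc1O | starting material
9 | methyl 2-hydroxy-4-methoxy-6-methylbenzoate | COC(=O)c1c(C)cc(OC)cc1O | intermediate
10 | methyl 3-formyl-2-hydroxy-4-methoxy-6-methylbenzoate | COC(=O)c1c(C)cc(OC)c(C=O)c1O | intermediate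
11 | 3-formyl-2-hydroxy-4-methoxy-6-methylbenzoic acid | OC(=O)c1c(C)cc(OC)c(C=O)c1O | intermediate
12 | depside aldehyde (a6 CHO, b1 I, b6 OTf) | COc1cc(C)c(C(=O)Oc2c(C)c(O)c(C(=O)OC)c(OS(=O)(=O)C(F)(F)F)c2I)c(O)c1C=O | intermediate
13 | depside alcohol (a6 CH2OH) | COc1cc(C)c(C(=O)Oc2c(C)c(O)c(C(=O)OC)c(OS(=O)(=O)C(F)(F)F)c2I)c(O)c1CO | intermediate
14 | aryne precursor (a6 CH2OTBS, free a5 and b4 phenols, b1 I, b6 OTf) | COc1cc(C)c(C(=O)Oc2c(C)c(O)c(C(=O)OC)c(OS(=O)(=O)C(F)(F)F)c2I)c(O)c1CO[Si](C)(C)C(C)(C)C | intermediate
15 | b1–b6 aryne as bis(chloromagnesium) phenoxide (not isolated) | COc1cc(C)c(C(=O)OC2=C(C)C(O[Mg]Cl)=C(C(=O)OC)C#C2)c(O[Mg]Cl)c1CO[Si](C)(C)C(C)(C)C | intermediate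
16 | depsidone b6 arylmagnesium chloride, b4 chloromagnesium phenoxide (not isolated) | COc1cc(C)c2c(c1CO[Si](C)(C)C(C)(C)C)Oc1c(c(C)c(O[Mg]Cl)c(C(=O)OC)c1[Mg]Cl)OC2=O | intermediate
17 | magnesium hemiaminal alkoxide at the b6 carbon (not isolated) | COc1cc(C)c2c(c1CO[Si](C)(C)C(C)(C)C)Oc1c(c(C)c(O[Mg]Cl)c(C(=O)OC)c1C(O[Mg]Cl)N(C)C)OC2=O | intermediate
18 | depsidone aldehyde (b6 CHO, b5 CO2Me, b4 OH, a6 CH2OTBS) | COc1cc(C)c2c(c1CO[Si](C)(C)C(C)(C)C)Oc1c(c(C)c(O)c(C(=O)OC)c1C=O)OC2=O | intermediate
19 | racemic lactol | COc1cc(C)c2c(c1CO)Oc1c(c(C)c(O)c3c1C(O)OC3=O)OC2=O | intermediate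
20 | (R)-lactol acetate with a6 CH2OAc | COc1cc(C)c2c(c1COC(C)=O)Oc1c(c(C)c(O)c3c1[C@H](OC(C)=O)OC3=O)OC2=O | intermediate
21 | (R)-lactol, CNP0367167.1 | COc1cc(C)c2c(c1CO)Oc1c(c(C)c(O)c3c1[C@H](O)OC3=O)OC2=O | target

**Count and risks**

Total steps: 16. Longest linear sequence: 13 steps (steps 1–6 and 10–16, from 1 to 21); the ring A branch (steps 7–9) joins at step 10.

Step 13 (bears the label). The tethered phenoxide may add too slowly, because the depside ester has to rotate out of its preferred conformer, so that the aryne is consumed intermolecularly, or the b1 arylmagnesium may undergo acyl migration before the triflate leaves. The fallback makes the two bonds one after the other by known reactions, setting out from 14. CuI/N,N-dimethylglycine, Cs2CO3, dioxane, 90 °C (intramolecular Ullmann O-arylation, selective for the iodide) would close the seven-membered ring to the b6-triflyloxy depsidone F1. Pd(OAc)2/1,3-bis(diphenylphosphino)propane, CO (1 atm), Et3SiH, Et3N, DMF, 70 °C (reductive carbonylation of the aryl triflate) would then install the b6 formyl group and return to the route at 18.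

Step 10. Acylation of the doubly ortho-substituted, weakly nucleophilic phenol by the equally hindered activated acid may be slow, so that rearrangement to the N-acylurea or self-condensation of the acid takes over. The fallback masks and activates the acid, setting out from 11. Ac2O, pyridine would give the O-acetyl acid F2, and (COCl)2 with cat. DMF its acid chloride F3. Acylation of 7 with Et3N and 4-(dimethylamino)pyridine in CH2Cl2 would give the a5-O-acetyl depside F4. Methanolysis of the doubly activated aryl acetate (K2CO3 cat., MeOH, 0 °C) would return to the route at 12.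

Step 15. The enzyme may bind the crowded lactol poorly, acetylate the S enantiomer, or act faster than the lactol racemises, so that enantiomeric purity or sense is lost. The fallback replaces the enzyme by a chiral acyl-transfer catalyst, setting out from 19: (R)- or (S)-2-phenyl-2,3-dihydrobenzo[d]imidazo[2,1-b]thiazole (benzotetramisole, the enantiomer chosen by a test run), Ac2O (2.2 equiv), iPr2NEt, CHCl3, 0 °C. This is an isothiourea-catalysed acylative dynamic kinetic resolution that also acetylates the primary alcohol, so it would return to the route directly at 20; no compound outside the list is made (F0).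

**Further compounds**

F1 | step 13 | b6-triflyloxy depsidone (b5 CO2Me, b4 OH, a6 CH2OTBS) | COc1cc(C)c2c(c1CO[Si](C)(C)C(C)(C)C)Oc1c(c(C)c(O)c(C(=O)OC)c1OS(=O)(=O)C(F)(F)F)OC2=O
F2 | step 10 | 2-acetoxy-3-formyl-4-methoxy-6-methylbenzoic acid | CC(=O)Oc1c(C=O)c(OC)cc(C)c1C(O)=O
F3 | step 10 | 2-acetoxy-3-formyl-4-methoxy-6-methylbenzoyl chloride | CC(=O)Oc1c(C=O)c(OC)cc(C)c1C(Cl)=O
F4 | step 10 | a5-O-acetyl depside aldehyde | COc1cc(C)c(C(=O)Oc2c(C)c(O)c(C(=O)OC)c(OS(=O)(=O)C(F)(F)F)c2I)c(OC(C)=O)c1C=O
F0 | step 15 | none | none
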